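The earlier runs and the new flask are calculated for an exercise.

A single flask cannot part substrate from target: substrate falls exactly as target rises, so one curve cannot separate their effects. The runs must be held against each other.

| setting | elm | oak | alder | ash |
|---|---|---|---|---|
| substrate | 0.400 M | 0.240 M | 1.20 M | 1.20 M |
| time |  |  |  | 130 min |

- elm run (time / min: [target] / M): 19: 0.0530; 37: 0.0940; 56: 0.1368; 74: 0.1708; 93: 0.2006; 110: 0.2231; 130: 0.2485
- oak run (time / min: [target] / M): 19: 0.0314; 37: 0.0556; 56: 0.0795; 74: 0.1008; 93: 0.1182; 110: 0.1361; 130: 0.1498
- alder run (time / min: [target] / M): 19: 0.1581; 37: 0.2875; 56: 0.4101; 74: 0.5068; 93: 0.5961; 110: 0.6736; 130: 0.7398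

(readings scatter by 0.002 M)

1. apparent order in [substrate] of the starting rate, round the charge of the elm run (the rate where two percent of its substrate have turned into target) (one fixed amount of target, the same in the runs compared)
2. the oak run starts with 0.160 M less of substrate than the elm run, and with no target. Compared where both hold the same amount of substrate, once fifteen percent of what the oak run was charged with has turned into target, is the oak run faster, slower or alike (within a tenth)?
3. target in the ash run at 130 min, as a share of the substrate charged

- Overall: substrate -> target.
- Constant volume, constant temperature.
- An order is taken over about fifteen percent of the charge, up and down.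

The early end comes first. At 19 min, the elm run holds 0.0530 M of target and the oak run 0.0314 M, so the log ratio of readings over the log ratio of charges gives an order of 1.02. But the scatter of the oak reading moves that by 0.125. Alder against elm is tighter and gives 0.995, though it reaches well above the elm charge. A harder objection: these readings share a time, not an amount of target.

The late end answers it, at 130 min:

| Run | Charge | Target, share of charge |
|---|---|---|
| elm | 0.400 M | 62.1% |
| oak | 0.240 M | 62.4% |
| alder | 1.20 M | 61.7% |

Target ranges from 0.1498 M to 0.7398 M, yet the shares stay within the oak scatter of 0.833% of charge. My reckoning is therefore order one, a first-order rate law.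

A direct test remains. Oak over its first 37 min averages 0.212 M of substrate, and elm from 74 min to 110 min averages 0.203 M, with far more target. Their rates stand at a ratio of 1.03, so I call them alike.

Alder's log of charge over remaining substrate, per minute, gives 0.00744 min⁻¹ at the first reading and 0.00737 min⁻¹ at the last, a gap inside the early scatter. Joining the ends gives 0.00740 min⁻¹, the turnover constant k, and so 61.8% for the ash run.

The forecast gives order 1, oak alike and ash 61.8%, finding “no sign of saturation or product inhibition”.

The flask gives 1.0, alike and 62.0%.

    substrate → target (0.007440 min⁻¹)

In the ash run, the single step turned substrate into target throughout the 130 min, while substrate fell from 1.20 M to 0.456 M. Target ended that time at 62.0% of the charge. The time that k gives for turning 0.5 of a charge is 93.6 min. The oak run, charged with 0.240 M, reached 0.5 of its charge at 93.2 min.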